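The route rests on cutting out C3 of the eriodictyol unit, the one CH(aryl) carbon that lies between the C4 ketone and C2 in ring C. Without it, ring C contracts to a racemic, enolisable 2-aryl benzofuran-3(2H)-one (6), and the carbon returns as an aryl diazomethane (12) that already carries the future ring D. One scandium-catalysed diazo homologation inserts this carbon: it forms C3–C4 and C2–C3, enlarges the furanone to ring C, and sets C2 (dynamic kinetic resolution) and C3 (trans). An iodine spectator on 12 then allows ring F to be grown by palladium chemistry that does not open ring C; C2'' is set by catalyst-controlled aryl addition to a chromone.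

Key step: step 9

Remarks on the chemistry
- Locants: the eriodictyol unit is numbered O1–C8a, with ring A (benzo), ring C (pyranone) and ring B (3,4-dioxygenated phenyl on C2). The naringenin unit carries double-primed locants, with ring D (benzo, bonded through C8'' to C3), ring F (pyranone) and ring E (4-oxygenated phenyl on C2''). Before ring F exists, the future ring D is numbered C1'–C6' (C1' becomes C8'', C2' becomes C8a'', C3' becomes C4a'', C4' becomes C5'', C6' becomes C7'').
- Configuration: the target is (2R,3S), 2,3-trans, in the eriodictyol unit and (2''S) in the naringenin unit. Compounds 13 to 16 are (2R,3S); 18 is (2R,3S,2''S).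
- Protecting groups: the C4' oxygen (para to the interflavonoid bond) is benzylated and the two ortho oxygens carry MOM groups. Only an oxygen ortho to the bond can therefore become O1'', which makes the C3–C8'' linkage unambiguous.
- Iodine spectator: the iodine at C3' is inert in step 9 and is the handle for ring F afterwards; it replaces an electrophilic acylation of a free polyphenol.
- Base sensitivity: after step 9 nothing more basic than a tertiary amine is used, because enolisation at C3 can open ring C by retro-oxa-Michael reaction and scramble C2.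
- Assumption: which antipode of the chiral ligand gives the required sense in steps 9 and 12 cannot be deduced with certainty. Both antipodes are accessible and the choice would be made on the first runs; for step 12 the (R)-ligand is written by analogy with the facial sense of this catalyst type with cyclic enones.
- Rotamers: compounds 13 to 16, 18 and 19 are expected to show slowly interconverting rotamers about the C3–C1' (C3–C8'') bond. These are conformers, not stereoisomers to be controlled.

Step 1
Reactants: 1 1,3,5-tris(benzyloxy)benzene; 2 3,4-bis(benzyloxy)phenylacetic acid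
Product: 3 2-[3,4-bis(benzyloxy)phenyl]-1-[2,4,6-tris(benzyloxy)phenyl]ethan-1-one
Conditions: 2, (CF3CO)2O (1.5 equiv), CH2Cl2, 0 °C, 30 min; then 1, 0 °C → rt
Reagents that add atoms: none
Why: Friedel–Crafts acylation by the mixed carboxylic–trifluoroacetic anhydride of 2: the phloroglucinol triether is nucleophilic enough to react without a metal Lewis acid, its three free positions are equivalent, and the aryl ketone formed is deactivated toward a second acylation, so the benzyl ethers are not at risk.

Step 2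
Reactants: 3 2-[3,4-bis(benzyloxy)phenyl]-1-[2,4,6-tris(benzyloxy)phenyl]ethan-1-one
Product: 4 1-[2,4-bis(benzyloxy)-6-hydroxyphenyl]-2-[3,4-bis(benzyloxy)phenyl]ethan-1-one
Conditions: BCl3 (1.1 equiv), CH2Cl2, −78 °C; H2O quench
Reagents that add atoms: none
Why: Chelation-controlled Lewis-acid ether cleavage: BCl3 binds the ketone oxygen and removes only a benzyl group ortho to the carbonyl, the two ortho ethers being equivalent and the boron chelate formed protecting the second one, while the remote benzyl ethers stay intact at −78 °C.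

Step 3
Reactants: 4 1-[2,4-bis(benzyloxy)-6-hydroxyphenyl]-2-[3,4-bis(benzyloxy)phenyl]ethan-1-one
Product: 6 racemic 4,6-bis(benzyloxy)-2-[3,4-bis(benzyloxy)phenyl]benzofuran-3(2H)-one, via α-bromo ketone 5 (not isolated)
Conditions: PhNMe3Br3 (1.0 equiv), THF, 0 °C; then NaOAc, EtOH, rt, argon
Reagents that add atoms: none
Why: α-Bromination of the readily enolised benzyl ketone by the tribromide salt, then intramolecular Williamson etherification (5-exo-tet) by the ortho phenol under a weak base closes the furanone; C2 is formed racemic, as the key step requires, and the air-sensitive product is kept under argon.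

Step 4
Reactants: 7 2,4,6-trihydroxybenzaldehyde
Product: 8 4-(benzyloxy)-2,6-dihydroxybenzaldehyde
Conditions: BnBr (1.0 equiv), NaHCO3, MeCN, 60 °C
Reagents that add atoms: benzyl bromide, BrCc1ccccc1
Why: Regioselective Williamson etherification: the C4 hydroxyl, para to the formyl group and not tied up in a hydrogen bond, is the most acidic and the most accessible, so a weak base and one equivalent of halide should benzylate it first (over-alkylated material is removed by chromatography).

Step 5
Reactants: 8 4-(benzyloxy)-2,6-dihydroxybenzaldehyde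
Product: 9 4-(benzyloxy)-2,6-bis(methoxymethoxy)benzaldehyde
Conditions: NaH (2.4 equiv), MOMCl (2.4 equiv), THF/DMF, 0 °C → rt
Reagents that add atoms: chloromethyl methyl ether, COCCl
Why: Williamson-type O-alkylation of both remaining phenols as methoxymethyl acetals, the strong base being needed to break the hydrogen bond of the chelated hydroxyl; the two acetals are orthogonal to the benzyl ether that must stay on the para oxygen.

Step 6
Reactants: 9 4-(benzyloxy)-2,6-bis(methoxymethoxy)benzaldehyde
Product: 10 4-(benzyloxy)-3-iodo-2,6-bis(methoxymethoxy)benzaldehyde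
Conditions: NIS (1.05 equiv), CF3CO2H (5 mol%), MeCN, 0 °C → rt
Reagents that add atoms: N-iodosuccinimide, O=C1CCC(=O)N1I
Why: Electrophilic aromatic iodination: the two free ring positions are equivalent and each is ortho or para to all three alkoxy groups, and the first iodine slows a second substitution; the catalytic acid at 0 °C should not cleave the acetals.

Step 7
Reactants: 10 4-(benzyloxy)-3-iodo-2,6-bis(methoxymethoxy)benzaldehyde
Product: 11 (E)-[4-(benzyloxy)-3-iodo-2,6-bis(methoxymethoxy)benzylidene]hydrazine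
Conditions: N2H4·H2O (10 equiv), EtOH, rt
Reagents that add atoms: hydrazine, NN
Why: Hydrazone condensation of the hindered aldehyde with a large excess of hydrazine, the excess suppressing azine formation.

Step 8
Reactants: 11 (E)-[4-(benzyloxy)-3-iodo-2,6-bis(methoxymethoxy)benzylidene]hydrazine
Product: 12 [4-(benzyloxy)-3-iodo-2,6-bis(methoxymethoxy)phenyl]diazomethane
Conditions: activated MnO2 (10 equiv), Na2SO4, PhMe, 0 °C, dark; cold filtration through Celite, used at once
Reagents that add atoms: none
Why: Dehydrogenation of the N-unsubstituted hydrazone to the aryl diazomethane (hydrazone oxidation); the two ortho alkoxy groups shield the diazo carbon from bimolecular decay, and the solution is filtered cold, titrated and used without concentration.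

Step 9
Reactants: 6 racemic 4,6-bis(benzyloxy)-2-[3,4-bis(benzyloxy)phenyl]benzofuran-3(2H)-one; 12 [4-(benzyloxy)-3-iodo-2,6-bis(methoxymethoxy)phenyl]diazomethane
Product: 13 (2R,3S)-5,7-bis(benzyloxy)-2-[3,4-bis(benzyloxy)phenyl]-3-[4-(benzyloxy)-3-iodo-2,6-bis(methoxymethoxy)phenyl]chroman-4-one
Conditions: Sc(OTf)3 (10 mol%), chiral tris(oxazoline) ligand i-Pr-trisox (12 mol%, antipode fixed by screening), 2,6-di-tert-butylpyridine (10 mol%), PhMe, −78 → −30 °C, 12 (1.5 equiv) added over 4 h; then rt until C3 is fully trans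
Reagents that add atoms: none
Why: Proposed new method: the nucleophilic diazo carbon of 12 adds to the scandium-activated C3 carbonyl of 6 to give a diazonium alkoxide, and a 1,2-shift of the furanone C2 onto that carbon with loss of N2 regenerates the ketone, so that the C3–C4 and C2–C3 bonds of 13 form in one operation; the closest known reaction type is the Sc(OTf)3-catalysed homologation of cycloalkanones with aryl diazomethanes to ring-enlarged α-aryl ketones (Büchner–Curtius–Schlotterbeck or Tiffeneau–Demjanov type), including its chiral oxazoline-ligand variants. Ring C is therefore closed by ring expansion of the five-membered ring through a 1,2-migration, not by a cyclisation, so no Baldwin mode applies. C2 migrates with retention, and because 6 racemises quickly through its enol (the aromatic 3-hydroxybenzofuran) the chiral scandium complex can consume only the (2S)-enantiomer of 6, which becomes (2R) in 13 (dynamic kinetic resolution; the descriptor changes only through the CIP priorities). C3 lies between the ketone and the aryl group, epimerises under the same Lewis acid and settles trans (3S) to the C2 aryl group, so it is under thermodynamic control by C2. The step needs migration of C2 and not of the ring-A carbon C3a: C2 is secondary and carries O1 and a para-benzyloxyphenyl group that stabilise positive charge in the migrating carbon, while migration of C3a would push the 2,6-disubstituted aryl group against the peri C4 benzyloxy group. It also needs carbonyl addition to outrun protonation of 12 by the acidic C2–H, which low temperature, slow addition of 12 and the shielding ortho substituents of 12 are meant to secure.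

Step 10
Reactants: 13 (2R,3S)-5,7-bis(benzyloxy)-2-[3,4-bis(benzyloxy)phenyl]-3-[4-(benzyloxy)-3-iodo-2,6-bis(methoxymethoxy)phenyl]chroman-4-one
Product: 14 (2R,3S)-5,7-bis(benzyloxy)-2-[3,4-bis(benzyloxy)phenyl]-3-{4-(benzyloxy)-2,6-bis(methoxymethoxy)-3-[3-(trimethylsilyl)prop-2-ynoyl]phenyl}chroman-4-one
Conditions: CO (1 atm), HC≡CSiMe3 (2 equiv), PdCl2(PPh3)2 (5 mol%), Et3N, THF, rt → 40 °C
Reagents that add atoms: carbon monoxide, [C-]#[O+]; ethynyltrimethylsilane, C#C[Si](C)(C)C
Why: Copper-free carbonylative Sonogashira coupling of the aryl iodide: the electron-rich, doubly ortho-substituted aryl–palladium intermediate should insert CO faster than it is alkynylated, and the only base is a tertiary amine, too weak to enolise C3 and open ring C.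

Step 11
Reactants: 14 (2R,3S)-5,7-bis(benzyloxy)-2-[3,4-bis(benzyloxy)phenyl]-3-{4-(benzyloxy)-2,6-bis(methoxymethoxy)-3-[3-(trimethylsilyl)prop-2-ynoyl]phenyl}chroman-4-one
Product: 16 (2R,3S)-5,7-bis(benzyloxy)-2-[3,4-bis(benzyloxy)phenyl]-3-[5-(benzyloxy)-7-hydroxy-4-oxo-4H-chromen-8-yl]chroman-4-one, via terminal ynone 15 (not isolated)
Conditions: Bu4NF/AcOH (1:1), THF, 0 °C; then 3 M HCl, MeOH/THF, 40 °C
Reagents that add atoms: none
Why: Buffered fluoride protodesilylation gives the terminal ynone, then acid-catalysed acetal cleavage frees the C2' hydroxyl, which closes ring F by 6-endo-dig oxa-Michael addition to the ynone (directly or through its methanol adduct); only this oxygen is ortho to the acyl group while the C4' oxygen stays benzylated, which fixes the C3–C8'' linkage, and the acid is kept mild so that the C7'' hydroxyl does not condense with the C4 ketone.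

Step 12
Reactants: 16 (2R,3S)-5,7-bis(benzyloxy)-2-[3,4-bis(benzyloxy)phenyl]-3-[5-(benzyloxy)-7-hydroxy-4-oxo-4H-chromen-8-yl]chroman-4-one; 17 4-(benzyloxy)phenylboronic acid
Product: 18 (2R,3S)-5,7-bis(benzyloxy)-2-[3,4-bis(benzyloxy)phenyl]-3-{(2S)-5-(benzyloxy)-2-[4-(benzyloxy)phenyl]-7-hydroxy-4-oxochroman-8-yl}chroman-4-one
Conditions: 17 (2 equiv), Pd(OCOCF3)2 (10 mol%), (R)-t-BuPyOx (12 mol%), NH4PF6 (30 mol%), H2O (5 equiv), ClCH2CH2Cl, 60 °C
Reagents that add atoms: none
Why: Catalyst-controlled conjugate addition of an arylboronic acid to the chromone (Hayashi–Miyaura-type 1,4-addition under divalent palladium–pyridine-oxazoline catalysis, no added base): the ligand decides which face of C2'' takes up the aryl group and so sets (2''S) independently of the remote C2 and C3 centres, and the slightly acidic medium cannot epimerise them.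

Step 13
Reactants: 18 (2R,3S)-5,7-bis(benzyloxy)-2-[3,4-bis(benzyloxy)phenyl]-3-{(2S)-5-(benzyloxy)-2-[4-(benzyloxy)phenyl]-7-hydroxy-4-oxochroman-8-yl}chroman-4-one
Product: 19 (2R,3S)-2-(3,4-dihydroxyphenyl)-5,7-dihydroxy-3-[(2S)-5,7-dihydroxy-2-(4-hydroxyphenyl)-4-oxochroman-8-yl]chroman-4-one (CNP0105436.2)
Conditions: H2 (1 atm), 10% Pd/C, EtOAc/MeOH, rt
Reagents that add atoms: none
Why: Hydrogenolysis of all six benzyl aryl ethers over palladium under neutral conditions, which epimerise none of the three stereocentres; the reaction is stopped at full debenzylation to avoid reduction of the aryl ketones or of the benzylic C2–O and C2''–O bonds.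

Compound list
1 | 1,3,5-tris(benzyloxy)benzene | c1c(OCc2ccccc2)cc(OCc2ccccc2)cc1OCc1ccccc1 | starting material
2 | 3,4-bis(benzyloxy)phenylacetic acid | OC(=O)Cc1ccc(OCc2ccccc2)c(OCc2ccccc2)c1 | starting material
3 | 2-[3,4-bis(benzyloxy)phenyl]-1-[2,4,6-tris(benzyloxy)phenyl]ethan-1-one | O=C(Cc1ccc(OCc2ccccc2)c(OCc2ccccc2)c1)c1c(OCc2ccccc2)cc(OCc2ccccc2)cc1OCc1ccccc1 | intermediate
4 | 1-[2,4-bis(benzyloxy)-6-hydroxyphenyl]-2-[3,4-bis(benzyloxy)phenyl]ethan-1-one | O=C(Cc1ccc(OCc2ccccc2)c(OCc2ccccc2)c1)c1c(O)cc(OCc2ccccc2)cc1OCc1ccccc1 | intermediate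
5 | racemic 1-[2,4-bis(benzyloxy)-6-hydroxyphenyl]-2-bromo-2-[3,4-bis(benzyloxy)phenyl]ethan-1-one (α-bromo ketone, not isolated) | O=C(C(Br)c1ccc(OCc2ccccc2)c(OCc2ccccc2)c1)c1c(O)cc(OCc2ccccc2)cc1OCc1ccccc1 | intermediate
6 | racemic 4,6-bis(benzyloxy)-2-[3,4-bis(benzyloxy)phenyl]benzofuran-3(2H)-one | O=C1C(c2ccc(OCc3ccccc3)c(OCc3ccccc3)c2)Oc2cc(OCc3ccccc3)cc(OCc3ccccc3)c21 | intermediate
7 | 2,4,6-trihydroxybenzaldehyde | O=Cc1c(O)cc(O)cc1O | starting material
8 | 4-(benzyloxy)-2,6-dihydroxybenzaldehyde | O=Cc1c(O)cc(OCc2ccccc2)cc1O | intermediate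
9 | 4-(benzyloxy)-2,6-bis(methoxymethoxy)benzaldehyde | O=Cc1c(OCOC)cc(OCc2ccccc2)cc1OCOC | intermediate
10 | 4-(benzyloxy)-3-iodo-2,6-bis(methoxymethoxy)benzaldehyde | O=Cc1c(OCOC)c(I)c(OCc2ccccc2)cc1OCOC | intermediate
11 | (E)-[4-(benzyloxy)-3-iodo-2,6-bis(methoxymethoxy)benzylidene]hydrazine | N/N=C/c1c(OCOC)c(I)c(OCc2ccccc2)cc1OCOC | intermediate
12 | [4-(benzyloxy)-3-iodo-2,6-bis(methoxymethoxy)phenyl]diazomethane | [N-]=[N+]=Cc1c(OCOC)c(I)c(OCc2ccccc2)cc1OCOC | intermediate
13 | (2R,3S)-5,7-bis(benzyloxy)-2-[3,4-bis(benzyloxy)phenyl]-3-[4-(benzyloxy)-3-iodo-2,6-bis(methoxymethoxy)phenyl]chroman-4-one | O=C1c2c(OCc3ccccc3)cc(OCc3ccccc3)cc2O[C@@H](c2ccc(OCc3ccccc3)c(OCc3ccccc3)c2)[C@@H]1c1c(OCOC)c(I)c(OCc2ccccc2)cc1OCOC | intermediate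
14 | (2R,3S)-5,7-bis(benzyloxy)-2-[3,4-bis(benzyloxy)phenyl]-3-{4-(benzyloxy)-2,6-bis(methoxymethoxy)-3-[3-(trimethylsilyl)prop-2-ynoyl]phenyl}chroman-4-one | O=C1c2c(OCc3ccccc3)cc(OCc3ccccc3)cc2O[C@@H](c2ccc(OCc3ccccc3)c(OCc3ccccc3)c2)[C@@H]1c1c(OCOC)c(C(=O)C#C[Si](C)(C)C)c(OCc2ccccc2)cc1OCOC | intermediate
15 | (2R,3S)-5,7-bis(benzyloxy)-2-[3,4-bis(benzyloxy)phenyl]-3-[4-(benzyloxy)-2,6-bis(methoxymethoxy)-3-(prop-2-ynoyl)phenyl]chroman-4-one (terminal ynone, not isolated) | O=C1c2c(OCc3ccccc3)cc(OCc3ccccc3)cc2O[C@@H](c2ccc(OCc3ccccc3)c(OCc3ccccc3)c2)[C@@H]1c1c(OCOC)c(C(=O)C#C)c(OCc2ccccc2)cc1OCOC | intermediate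
16 | (2R,3S)-5,7-bis(benzyloxy)-2-[3,4-bis(benzyloxy)phenyl]-3-[5-(benzyloxy)-7-hydroxy-4-oxo-4H-chromen-8-yl]chroman-4-one | O=C1c2c(OCc3ccccc3)cc(OCc3ccccc3)cc2O[C@@H](c2ccc(OCc3ccccc3)c(OCc3ccccc3)c2)[C@@H]1c1c(O)cc(OCc2ccccc2)c2c(=O)ccoc12 | intermediate
17 | 4-(benzyloxy)phenylboronic acid | OB(O)c1ccc(OCc2ccccc2)cc1 | starting material
18 | (2R,3S)-5,7-bis(benzyloxy)-2-[3,4-bis(benzyloxy)phenyl]-3-{(2S)-5-(benzyloxy)-2-[4-(benzyloxy)phenyl]-7-hydroxy-4-oxochroman-8-yl}chroman-4-one | O=C1c2c(OCc3ccccc3)cc(OCc3ccccc3)cc2O[C@@H](c2ccc(OCc3ccccc3)c(OCc3ccccc3)c2)[C@@H]1c1c(O)cc(OCc2ccccc2)c2C(=O)C[C@@H](c3ccc(OCc4ccccc4)cc3)Oc12 | intermediate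
19 | (2R,3S)-2-(3,4-dihydroxyphenyl)-5,7-dihydroxy-3-[(2S)-5,7-dihydroxy-2-(4-hydroxyphenyl)-4-oxochroman-8-yl]chroman-4-one | O=C1C[C@@H](c2ccc(O)cc2)Oc2c1c(O)cc(O)c2[C@@H]1C(=O)c2c(O)cc(O)cc2O[C@H]1c1ccc(O)c(O)c1 | target

Total step count: 13. Longest linear sequence: 10 steps (7 → 8 → 9 → 10 → 11 → 12 → 13 → 14 → 16 → 18 → 19, steps 4 to 13); steps 1 to 3 form the convergent branch to 6.

Steps most likely to fail

Step 9 (the proposed new method). Four processes may defeat it:
- the migration may take the ring-A carbon C3a instead of C2, giving the isomeric chroman-3-one skeleton;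
- the acidic C2–H of 6 may protonate 12, so that the enolate is O- or C-benzylated;
- addition to the hindered, deactivated carbonyl may be slower than decay of the diazo compound;
- the catalyst may fail to distinguish the enantiomers of 6.

Fallback with known chemistry, setting out from 7 and 12 and coming back at 13: 7 would be benzylated twice (BnBr, K2CO3, DMF; the chelated hydroxyl remains) to 2,4-bis(benzyloxy)-6-hydroxybenzaldehyde F1, then silylated (TBSCl, imidazole) to 2,4-bis(benzyloxy)-6-[(tert-butyldimethylsilyl)oxy]benzaldehyde F2. F2 would be homologated with 12 under Sc(OTf)3 catalysis (formyl C–H insertion, a Roskamp-type reaction in which hydrogen migrates in preference to the aryl group) to the silyl-protected deoxybenzoin F3. Buffered fluoride (Bu4NF/AcOH) would free the phenol to give the hydroxy deoxybenzoin F4. Piperidine-catalysed condensation of F4 with 3,4-bis(benzyloxy)benzaldehyde (Knoevenagel condensation followed by oxa-Michael closure, the classical 2,3-diarylchromanone synthesis) should give the trans product as the racemate of 13 and its (2S,3R)-enantiomer F5, to be separated by preparative HPLC on a chiral stationary phase.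

Step 10. Direct alkynylation may outrun CO insertion, or oxidative addition at the doubly ortho-substituted aryl iodide may be slow and end in protodeiodination.

Fallback, setting out from 13 and coming back at 16: Stille coupling with tributyl(1-ethoxyvinyl)stannane (PdCl2(PPh3)2, PhMe, 100 °C) would give the enol ether F6, hydrolysed with dilute HCl to the methyl ketone F7. Condensation with Me2NCH(OMe)2 at the lowest workable temperature would give the enaminone F8. This reagent is basic enough to threaten ring C, which is why this order is only the reserve; the integrity of C2 would be checked by chiral HPLC. 3 M HCl in MeOH would then remove the acetals and close the chromone 16 by addition–elimination.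

Step 12. The electron-rich, 8-substituted chromone may take up the arylpalladium species slowly, 17 may protodeboronate, or the facial selectivity may be low.

Fallback, setting out from 13 and coming back at 18: 13 would be taken through the enol ether F6 to the methyl ketone F7 as above. HCl in MeOH would remove the acetals to give the dihydroxy ketone F9. Acid-catalysed Claisen–Schmidt condensation with 4-(benzyloxy)benzaldehyde (SOCl2 in EtOH) would give the chalcone F10. Acid-mediated oxa-Michael closure (chalcone–flavanone isomerisation; only the C2' hydroxyl is ortho to the enone) would give 18 together with its (2''R)-epimer F11. These are diastereomers and would be separated by preparative HPLC; in this reserve C2'' is not set by a catalyst.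

Further compounds
F1 | step 9 | 2,4-bis(benzyloxy)-6-hydroxybenzaldehyde | O=Cc1c(O)cc(OCc2ccccc2)cc1OCc1ccccc1
F2 | step 9 | 2,4-bis(benzyloxy)-6-[(tert-butyldimethylsilyl)oxy]benzaldehyde | O=Cc1c(O[Si](C)(C)C(C)(C)C)cc(OCc2ccccc2)cc1OCc1ccccc1
F3 | step 9 | 1-{2,4-bis(benzyloxy)-6-[(tert-butyldimethylsilyl)oxy]phenyl}-2-[4-(benzyloxy)-3-iodo-2,6-bis(methoxymethoxy)phenyl]ethan-1-one | O=C(Cc1c(OCOC)c(I)c(OCc2ccccc2)cc1OCOC)c1c(O[Si](C)(C)C(C)(C)C)cc(OCc2ccccc2)cc1OCc1ccccc1
F4 | step 9 | 1-[2,4-bis(benzyloxy)-6-hydroxyphenyl]-2-[4-(benzyloxy)-3-iodo-2,6-bis(methoxymethoxy)phenyl]ethan-1-one | O=C(Cc1c(OCOC)c(I)c(OCc2ccccc2)cc1OCOC)c1c(O)cc(OCc2ccccc2)cc1OCc1ccccc1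
F5 | step 9 | (2S,3R)-5,7-bis(benzyloxy)-2-[3,4-bis(benzyloxy)phenyl]-3-[4-(benzyloxy)-3-iodo-2,6-bis(methoxymethoxy)phenyl]chroman-4-one (enantiomer of 13) | O=C1c2c(OCc3ccccc3)cc(OCc3ccccc3)cc2O[C@H](c2ccc(OCc3ccccc3)c(OCc3ccccc3)c2)[C@H]1c1c(OCOC)c(I)c(OCc2ccccc2)cc1OCOC
F6 | step 10 | (2R,3S)-5,7-bis(benzyloxy)-2-[3,4-bis(benzyloxy)phenyl]-3-[4-(benzyloxy)-3-(1-ethoxyvinyl)-2,6-bis(methoxymethoxy)phenyl]chroman-4-one | O=C1c2c(OCc3ccccc3)cc(OCc3ccccc3)cc2O[C@@H](c2ccc(OCc3ccccc3)c(OCc3ccccc3)c2)[C@@H]1c1c(OCOC)c(C(=C)OCC)c(OCc2ccccc2)cc1OCOC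
F7 | step 10 | (2R,3S)-3-[3-acetyl-4-(benzyloxy)-2,6-bis(methoxymethoxy)phenyl]-5,7-bis(benzyloxy)-2-[3,4-bis(benzyloxy)phenyl]chroman-4-one | O=C1c2c(OCc3ccccc3)cc(OCc3ccccc3)cc2O[C@@H](c2ccc(OCc3ccccc3)c(OCc3ccccc3)c2)[C@@H]1c1c(OCOC)c(C(C)=O)c(OCc2ccccc2)cc1OCOC
F8 | step 10 | (2R,3S)-5,7-bis(benzyloxy)-2-[3,4-bis(benzyloxy)phenyl]-3-{4-(benzyloxy)-3-[(E)-3-(dimethylamino)prop-2-enoyl]-2,6-bis(methoxymethoxy)phenyl}chroman-4-one | O=C1c2c(OCc3ccccc3)cc(OCc3ccccc3)cc2O[C@@H](c2ccc(OCc3ccccc3)c(OCc3ccccc3)c2)[C@@H]1c1c(OCOC)c(C(=O)/C=C/N(C)C)c(OCc2ccccc2)cc1OCOC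
F9 | step 12 | (2R,3S)-3-[3-acetyl-4-(benzyloxy)-2,6-dihydroxyphenyl]-5,7-bis(benzyloxy)-2-[3,4-bis(benzyloxy)phenyl]chroman-4-one | O=C1c2c(OCc3ccccc3)cc(OCc3ccccc3)cc2O[C@@H](c2ccc(OCc3ccccc3)c(OCc3ccccc3)c2)[C@@H]1c1c(O)c(C(C)=O)c(OCc2ccccc2)cc1O
F10 | step 12 | (2R,3S)-5,7-bis(benzyloxy)-2-[3,4-bis(benzyloxy)phenyl]-3-{4-(benzyloxy)-3-[(E)-3-(4-(benzyloxy)phenyl)prop-2-enoyl]-2,6-dihydroxyphenyl}chroman-4-one | O=C1c2c(OCc3ccccc3)cc(OCc3ccccc3)cc2O[C@@H](c2ccc(OCc3ccccc3)c(OCc3ccccc3)c2)[C@@H]1c1c(O)c(C(=O)/C=C/c2ccc(OCc3ccccc3)cc2)c(OCc2ccccc2)cc1O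
F11 | step 12 | (2R,3S)-5,7-bis(benzyloxy)-2-[3,4-bis(benzyloxy)phenyl]-3-{(2R)-5-(benzyloxy)-2-[4-(benzyloxy)phenyl]-7-hydroxy-4-oxochroman-8-yl}chroman-4-one (C2'' epimer of 18) | O=C1c2c(OCc3ccccc3)cc(OCc3ccccc3)cc2O[C@@H](c2ccc(OCc3ccccc3)c(OCc3ccccc3)c2)[C@@H]1c1c(O)cc(OCc2ccccc2)c2C(=O)C[C@H](c3ccc(OCc4ccccc4)cc3)Oc12
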